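The oxolane is disconnected at O1–C2 and C4–C5. The key step exploits the O1–C5H2 segment of the ring, flanked by aryl-bearing C2 and carbinol C4, as a glycolate C,O-dinucleophile. C2, C3, C4 and the exocyclic CH2O carbon come from an aryl(methylsulfanyl)methylidene malonate. In one anionic operation the glycolate oxygen displaces thiolate at the aryl-bearing carbon and the glycolate carbon closes onto a malonate ester, giving an achiral 3-hydroxyfuran; its tert-butyl ester is a traceless activating group. After decarboxylation, a reagent-controlled ketone reduction sets C4, and hydrogenation anti to its silyl ether installs the all-cis C2/C3/C4 triad.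

Key step: step 2

Assumption: compound 8 is taken to react through its 4-oxo-4,5-dihydrofuran (keto) tautomer, and the sense of the oxazaborolidine reduction is assigned with the sp2 ring carbon C3 as the larger ketone substituent.

Step 1
Reactants: 1 3,4-dimethoxyphenylmagnesium bromide (THF solution); 2 dimethyl 2-[bis(methylsulfanyl)methylidene]propanedioate
Product: 3 dimethyl 2-[(3,4-dimethoxyphenyl)(methylsulfanyl)methylidene]propanedioate
Conditions: CuBr·SMe2 (10 mol%), THF, −78 to 0 °C; aq. NH4Cl
Reagents that add atoms: none
Why: Copper-catalysed conjugate addition–elimination (vinylic substitution) of the aryl Grignard on the push–pull ketene dithioacetal replaces one methylsulfanyl group; the β-carbon should react faster than the cross-conjugated ester carbonyls, and the aryl-substituted product is less electrophilic than 2, so the reaction should stop after one substitution.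

Step 2
Reactants: 3 dimethyl 2-[(3,4-dimethoxyphenyl)(methylsulfanyl)methylidene]propanedioate; 4 tert-butyl 2-hydroxyacetate (tert-butyl glycolate)
Product: 6 2-tert-butyl 4-methyl 5-(3,4-dimethoxyphenyl)-3-hydroxyfuran-2,4-dicarboxylate, via enol ether 5 (not isolated)
Conditions: NaH (2.4 equiv), THF, 0 to 50 °C; then 1 M HCl, 0 °C
Reagents that add atoms: none
Why: The sodium alkoxide of 4 adds to the aryl-bearing β-carbon of the doubly activated alkene 3 and expels methanethiolate (addition–elimination), forming the O–C(aryl) bond and enol ether 5; a second equivalent of NaH then deprotonates the O–CH2–CO2tBu carbon, whose enolate attacks the cis-disposed malonate ester carbonyl and expels methoxide, forming the CH–C(O) bond, and tautomerisation to the aromatic 3-hydroxyfuran sodium salt makes the sequence irreversible. The closest known reaction type is the oxygen analogue of the Fiesselmann thiophene synthesis, the base-mediated condensation of glycolates with alkoxymethylidene malonates or β-halo acrylates to 3-hydroxyfuran-2-carboxylates. The furan ring closes by a 5-exo-trig Dieckmann-type acyl substitution of the glycolate enolate carbon on the ester carbonyl. No stereocentre is formed: 6 is planar and achiral by design, so no element of control is needed here and all three stereocentres are set later from one reduction. The step needs substitution at the vinylic carbon to outrun transesterification, and a single ring-closure mode: the two malonate esters are equivalent, 5 has no acidic C–H other than the glycolate CH2, and the tert-butyl ester resists alkoxide attack and marks the carboxyl that is removed in step 3.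

Step 3
Reactants: 6 2-tert-butyl 4-methyl 5-(3,4-dimethoxyphenyl)-3-hydroxyfuran-2,4-dicarboxylate
Product: 8 methyl 2-(3,4-dimethoxyphenyl)-4-oxo-4,5-dihydrofuran-3-carboxylate, via furoic acid 7 (not isolated)
Conditions: p-TsOH·H2O (0.2 equiv), toluene, 90 °C
Reagents that add atoms: none
Why: Acid-catalysed loss of isobutene from the tert-butyl ester gives the 3-hydroxy-2-furoic acid 7, a vinylogous β-keto acid that should decarboxylate through its keto tautomer and settle as the 3(2H)-furanone 8 (dealkylative decarboxylation of a tert-butyl β-keto ester); the methyl ester on the sp2 carbon is not a β-keto acid precursor and should survive.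

Step 4
Reactants: 8 methyl 2-(3,4-dimethoxyphenyl)-4-oxo-4,5-dihydrofuran-3-carboxylate
Product: 9 methyl (4S)-2-(3,4-dimethoxyphenyl)-4-hydroxy-4,5-dihydrofuran-3-carboxylate
Conditions: (S)-2-methyl-CBS-oxazaborolidine (20 mol%), BH3·SMe2 (0.7 equiv), THF, −20 °C; aq. NaHCO3 work-up
Reagents that add atoms: none
Why: Corey–Bakshi–Shibata reduction: the oxazaborolidine binds the ketone oxygen anti to the larger sp2 C3 side and delivers hydride from the coordinated borane to one carbonyl face, which should set C4 as S (1,2-reduction); the deactivated, vinylogous-ester carbonyl keeps the uncatalysed background reduction slow, and a non-acidic work-up avoids dehydration to a furan.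

Step 5
Reactants: 9 methyl (4S)-2-(3,4-dimethoxyphenyl)-4-hydroxy-4,5-dihydrofuran-3-carboxylate
Product: 10 methyl (4S)-4-[(tert-butyldimethylsilyl)oxy]-2-(3,4-dimethoxyphenyl)-4,5-dihydrofuran-3-carboxylate
Conditions: TBSCl, imidazole, DMF, 0 °C to rt
Reagents that add atoms: tert-butyldimethylsilyl chloride, CC(C)(C)[Si](C)(C)Cl
Why: Standard silylation under mildly basic conditions, which avoids the acid-promoted dehydration of 9 to a furan and places a bulky group on one face of the ring for step 6.

Step 6
Reactants: 10 methyl (4S)-4-[(tert-butyldimethylsilyl)oxy]-2-(3,4-dimethoxyphenyl)-4,5-dihydrofuran-3-carboxylate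
Product: 11 methyl (2S,3S,4S)-4-[(tert-butyldimethylsilyl)oxy]-2-(3,4-dimethoxyphenyl)oxolane-3-carboxylate
Conditions: H2 (5 bar), 10% Pd/C (palladium on carbon), pyridine (0.5 equiv), EtOAc, rt
Reagents that add atoms: none
Why: Heterogeneous syn-hydrogenation of the tetrasubstituted C2=C3 bond: the alkene should adsorb on the face opposite the C4 silyloxy group, so both new hydrogens end up trans to it and the aryl, ester and silyloxy groups all cis (2S,3S,4S); pyridine tempers the catalyst against benzylic C–O hydrogenolysis.

Step 7
Reactants: 11 methyl (2S,3S,4S)-4-[(tert-butyldimethylsilyl)oxy]-2-(3,4-dimethoxyphenyl)oxolane-3-carboxylate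
Product: 13 (3S,4R,5S)-5-(3,4-dimethoxyphenyl)-4-(hydroxymethyl)oxolan-3-ol, via silyl ether alcohol 12 (not isolated)
Conditions: LiAlH4, THF, 0 °C; Rochelle-salt work-up; then TBAF, THF, rt; aq. NH4Cl
Reagents that add atoms: none
Why: Hydride reduction of the methyl ester to the primary alcohol at low temperature (faster than epimerisation at C3), followed by fluoride cleavage of the silyl ether; no stereocentre is touched (the descriptor at the former C3 changes only through priority rules).

Step 8
Reactants: 13 (3S,4R,5S)-5-(3,4-dimethoxyphenyl)-4-(hydroxymethyl)oxolan-3-ol; 14 3,4-dimethoxybenzoyl chloride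
Product: 15 [(2S,3R,4S)-2-(3,4-dimethoxyphenyl)-4-hydroxyoxolan-3-yl]methyl 3,4-dimethoxybenzoate
Conditions: pyridine, CH2Cl2, −20 to 0 °C (1.05 equiv of 14)
Reagents that add atoms: none
Why: Chemoselective acylation: the primary hydroxyl should react faster with the aroyl chloride than the secondary C4 hydroxyl, which is flanked by a cis substituent, so one equivalent at low temperature should give the monoester; the conditions are non-acidic and leave the benzylic C2 centre untouched.

Compound list
1 | 3,4-dimethoxyphenylmagnesium bromide | COc1ccc([Mg]Br)cc1OC | starting material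
2 | dimethyl 2-[bis(methylsulfanyl)methylidene]propanedioate | COC(=O)C(C(=O)OC)=C(SC)SC | starting material
3 | dimethyl 2-[(3,4-dimethoxyphenyl)(methylsulfanyl)methylidene]propanedioate | COC(=O)C(C(=O)OC)=C(SC)c1ccc(OC)c(OC)c1 | intermediate
4 | tert-butyl 2-hydroxyacetate | CC(C)(C)OC(=O)CO | starting material
5 | dimethyl 2-[(2-tert-butoxy-2-oxoethoxy)(3,4-dimethoxyphenyl)methylidene]propanedioate | COC(=O)C(C(=O)OC)=C(OCC(=O)OC(C)(C)C)c1ccc(OC)c(OC)c1 | intermediate
6 | 2-tert-butyl 4-methyl 5-(3,4-dimethoxyphenyl)-3-hydroxyfuran-2,4-dicarboxylate | COC(=O)c1c(O)c(C(=O)OC(C)(C)C)oc1-c1ccc(OC)c(OC)c1 | intermediate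
7 | 5-(3,4-dimethoxyphenyl)-3-hydroxy-4-(methoxycarbonyl)furan-2-carboxylic acid | COC(=O)c1c(O)c(C(=O)O)oc1-c1ccc(OC)c(OC)c1 | intermediate
8 | methyl 2-(3,4-dimethoxyphenyl)-4-oxo-4,5-dihydrofuran-3-carboxylate | COC(=O)C1=C(c2ccc(OC)c(OC)c2)OCC1=O | intermediate
9 | methyl (4S)-2-(3,4-dimethoxyphenyl)-4-hydroxy-4,5-dihydrofuran-3-carboxylate | COC(=O)C1=C(c2ccc(OC)c(OC)c2)OC[C@H]1O | intermediate
10 | methyl (4S)-4-[(tert-butyldimethylsilyl)oxy]-2-(3,4-dimethoxyphenyl)-4,5-dihydrofuran-3-carboxylate | COC(=O)C1=C(c2ccc(OC)c(OC)c2)OC[C@H]1O[Si](C)(C)C(C)(C)C | intermediate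
11 | methyl (2S,3S,4S)-4-[(tert-butyldimethylsilyl)oxy]-2-(3,4-dimethoxyphenyl)oxolane-3-carboxylate | COC(=O)[C@@H]1[C@H](O[Si](C)(C)C(C)(C)C)CO[C@@H]1c1ccc(OC)c(OC)c1 | intermediate
12 | [(2S,3S,4S)-4-[(tert-butyldimethylsilyl)oxy]-2-(3,4-dimethoxyphenyl)oxolan-3-yl]methanol | OC[C@@H]1[C@H](O[Si](C)(C)C(C)(C)C)CO[C@@H]1c1ccc(OC)c(OC)c1 | intermediate
13 | (3S,4R,5S)-5-(3,4-dimethoxyphenyl)-4-(hydroxymethyl)oxolan-3-ol | OC[C@@H]1[C@H](O)CO[C@@H]1c1ccc(OC)c(OC)c1 | intermediate
14 | 3,4-dimethoxybenzoyl chloride | COc1ccc(C(=O)Cl)cc1OC | starting material
15 | [(2S,3R,4S)-2-(3,4-dimethoxyphenyl)-4-hydroxyoxolan-3-yl]methyl 3,4-dimethoxybenzoate | COc1ccc(C(=O)OC[C@@H]2[C@H](O)CO[C@@H]2c2ccc(OC)c(OC)c2)cc1OC | target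

Total step count: 8
Longest linear sequence: 8 steps (from 1 and 2 to 15)

Steps most likely to fail

Step 2. Displacement of the methylsulfanyl group at the hindered, donor-stabilised vinylic carbon may be slower than transesterification or self-condensation of the glycolate, so that the ring never closes. The fallback leaves the route at 3, which is oxidised (mCPBA, CH2Cl2, 0 °C) to the sulfone dimethyl 2-[(3,4-dimethoxyphenyl)(methanesulfonyl)methylidene]propanedioate F1. Methanesulfinate is a much better nucleofuge, so 4 and NaH (THF, −20 °C to rt) should substitute at low temperature through 5, and the same Dieckmann closure should follow in the same flask. The fallback comes back to the route at 6.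

Step 4. The oxazaborolidine may discriminate poorly between the two carbonyl faces of this vinylogous ester, or conjugate hydride addition and slow turnover may erode the outcome. The fallback sets out from 8 and replaces the borane reduction by a ketoreductase (NADPH-dependent alcohol dehydrogenase class; glucose dehydrogenase and glucose for cofactor recycling, phosphate buffer pH 7, DMSO co-solvent, 30 °C), chosen by screening for the (S)-alcohol. It comes back to the route at 9 and makes no new compound (F0).

Step 6. Facial selectivity on the catalyst surface may be poor, the benzylic or allylic C–O bonds may undergo hydrogenolysis, or the tetrasubstituted alkene may not reduce at all. The fallback sets out from 10 and builds the two centres in separate ionic events: LiBH(s-Bu)3 (THF, −78 °C) should add hydride to C2 anti to the silyloxy group and give the lithium ester enolate of 11 F2 (C3 planar, C2 and C4 as in 11). Protonation at −78 °C with 2,6-di-tert-butyl-4-methylphenol from the face opposite both ring substituents should then place the ester cis to them. The fallback comes back to the route at 11.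

Further compounds
F1 | step 2 | dimethyl 2-[(3,4-dimethoxyphenyl)(methanesulfonyl)methylidene]propanedioate | COC(=O)C(C(=O)OC)=C(c1ccc(OC)c(OC)c1)S(C)(=O)=O
F0 | step 4 | none | none
F2 | step 6 | lithium ester enolate of 11 (C3 planar, C2 and C4 as in 11) | COC([O-])=C1[C@H](O[Si](C)(C)C(C)(C)C)CO[C@@H]1c1ccc(OC)c(OC)c1.[Li+]
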